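**Retrosynthetic overview**

1. Locants follow the labdane skeleton: ring A = C1–C5 + C10; ring B = C5–C10; C19 = lactone carbonyl on C4 (C18 = its methyl); C20 = CH2OAc on C10; C17 = methyl on C8; oxolane = C9–C11–C12–C13–O; dihydrofuran = C13–C14=C15–O–C16.
2. Target ⇒ ring B acid with a C7=C8 alkene (C14=C15 by lactol dehydration, C20–OAc from the C20 acid, C8–H by hydroxyl-directed hydrogenation) ⇒ key disconnection of C9–C10 by Ireland–Claisen rearrangement of a tricyclic bis-lactone (ring A, 19,6-γ-lactone, temporary C20–O–C7 δ-lactone) that carries on C7 a (Z)-2-alkylidene-oxolane (C8=C9). The shift closes ring B and opens the δ-lactone.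
3. Feature that allows this: C10 bears the oxygenated carbon C20 (a reduced carboxyl), C9 bears the oxolane oxygen (an enol-ether terminus), and C7–C8 of ring B can be an alkene. Ring B therefore holds the γ,δ-unsaturated acid retron C20–C10–C9–C8=C7, with the ester oxygen placed on C7 of the same six-membered ring.
4. Bis-lactone ⇒ (E)-enyne (Sonogashira union at C7–C8 of a ring A vinyl iodide and an alkynyl tertiary alcohol) via Shi epoxidation, epoxide-opening γ-lactonisation (inversion at C6), δ-lactonisation, 5-exo-dig iodoetherification and Negishi methylation. Ring A comes from a menthyloxy butenolide by Michael–alkylation annulation; C13 from a Sharpless epoxidation.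
5. Order of ring formation: butenolide lactone → ring A → 19,6-γ-lactone (re-closed) → δ-lactone (temporary) → oxolane → ring B (key step) → dihydrofuran.

Key step: step 18

Remark: C10 is formed as a pair of epimers in step 3 and is written without configuration in 6–10 and 21–26 (both epimers give the same ketene acetal 27, and step 18 then sets C10); the hemiacetal carbons of lactols 8 and 36 are anomer mixtures.

**Route**

Step 1
Reactants: 1 3-methylfuran-2(5H)-one
Product: 2 5-bromo-3-methylfuran-2(5H)-one (racemic)
Conditions: NBS, AIBN (cat.), PhCF3, 85 °C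
Reagents that add atoms: N-bromosuccinimide, O=C1CCC(=O)N1Br
Why: Wohl–Ziegler radical bromination should take place at C5–H, which is both allylic and next to the ring oxygen, to give the γ-bromobutenolide.

Step 2
Reactants: 2 5-bromo-3-methylfuran-2(5H)-one; 3 (−)-menthol
Product: 4 (5R)-3-methyl-5-[(1R,2S,5R)-menthyloxy]furan-2(5H)-one
Conditions: Ag2CO3, 4 Å MS, CH2Cl2, rt, dark; crystallisation; mother liquor re-equilibrated with CSA (cat.) and recycled
Reagents that add atoms: none
Why: Silver-assisted SN1 substitution of the Koenigs–Knorr type through the furanone oxocarbenium ion should give both acetal epimers, from which the (5R) epimer is taken by crystallisation, so that the acetal carbon becomes the source of absolute configuration for ring A.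

Step 3
Reactants: 4 (5R)-3-methyl-5-menthyloxyfuran-2(5H)-one; 5 methyl 5-bromopentanoate
Product: 7 methyl (3R,3aR,7aS)-7a-methyl-3-[(1R,2S,5R)-menthyloxy]-1-oxooctahydroisobenzofuran-4-carboxylate (C10 epimers), via lithium lactone enolate 6 (not isolated)
Conditions: 5, LiN(iPr)2, THF, −78 °C; then 4, −78 °C; then DMPU, −78 → 0 °C
Reagents that add atoms: none
Why: In this Michael-initiated ring closure the ester enolate should add to the butenolide β-carbon anti to the menthyloxy group (sets C5), and the resulting α-methyl lactone enolate should close ring A by 6-exo-tet alkylation on the face of the new chain, which gives the cis-fused lactone and the quaternary C4.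

Step 4
Reactants: 7 bicyclic lactone acetal
Product: 8 methyl (3aR,7aS)-3-hydroxy-7a-methyl-1-oxooctahydroisobenzofuran-4-carboxylate (lactol anomers, C10 epimers)
Conditions: TFA/H2O (9:1), rt
Reagents that add atoms: water, O
Why: Acid hydrolysis of the acyl acetal should release menthol and leave the hydroxy lactone, the ring tautomer of the 2-formyl acid.

Step 5
Reactants: 8 hydroxy lactone
Product: 9 1-tert-butyl 3-methyl (1S,2R)-2-formyl-1-methylcyclohexane-1,3-dicarboxylate (C10 epimers)
Conditions: O-tert-butyl-N,N′-diisopropylisourea, CH2Cl2, rt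
Reagents that add atoms: O-tert-butyl-N,N′-diisopropylisourea, CC(C)NC(=NC(C)C)OC(C)(C)C
Why: Isourea esterification of the open-chain acid tautomer under neutral conditions should trap the open form as the aldehyde tert-butyl ester without epimerising C5, and it makes the C19 ester the one that can later act as a neighbouring group.

Step 6
Reactants: 9 aldehyde diester
Product: 10 1-tert-butyl 3-methyl (1S,2S)-2-[(E)-2-iodoethenyl]-1-methylcyclohexane-1,3-dicarboxylate (C10 epimers)
Conditions: CrCl2, CHI3, THF/dioxane, 0 °C → rt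
Reagents that add atoms: iodoform, IC(I)I
Why: Takai olefination with the geminal dichromium reagent should convert the hindered aldehyde into the (E)-iodoalkene under non-basic conditions.

Step 7
Reactants: 11 prop-2-yn-1-ol; 12 (4-bromobut-1-yn-1-yl)trimethylsilane
Product: 14 2-methylidene-6-(trimethylsilyl)hex-5-yn-1-ol, via Grignard reagent 13 (not isolated)
Conditions: 12, Mg, THF, rt; then 11 (pre-treated with EtMgBr, 1 equiv), CuI (10 mol %), THF, −10 °C → rt; aq. NH4Cl
Reagents that add atoms: none
Why: Copper-catalysed anti-carbomagnesiation of the propargylic magnesium alkoxide should deliver the alkyl group to the internal alkyne carbon and give the 2-substituted allylic alcohol after protonolysis.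

Step 8
Reactants: 14 allylic alcohol
Product: 15 [(2S)-2-[4-(trimethylsilyl)but-3-yn-1-yl]oxiran-2-yl]methanol
Conditions: Ti(OiPr)4 (10 mol %), L-(+)-diethyl tartrate (12 mol %), t-BuOOH, 4 Å MS, CH2Cl2, −20 °C
Reagents that add atoms: tert-butyl hydroperoxide, CC(C)(C)OO
Why: Sharpless asymmetric epoxidation of the 2-substituted allylic alcohol with the L-(+)-tartrate ligand should give the (S)-epoxy alcohol and thereby set C13.

Step 9
Reactants: 15 epoxy alcohol
Product: 16 (2R)-2-(prop-2-en-1-yl)-6-(trimethylsilyl)hex-5-yne-1,2-diol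
Conditions: vinylmagnesium bromide (3 equiv), CuI (10 mol %), THF, −40 → 0 °C
Reagents that add atoms: vinylmagnesium bromide, C=C[Mg]Br
Why: Copper-catalysed SN2 opening of the 2,2-disubstituted epoxide at its CH2 end leaves the C13–O bond untouched, and a Payne rearrangement of the alkoxide would be degenerate and stereoretentive, so C13 should be kept.

Step 10
Reactants: 16 diol
Product: 17 (2R)-1-[(tert-butyldiphenylsilyl)oxy]-2-(prop-2-en-1-yl)-6-(trimethylsilyl)hex-5-yn-2-ol
Conditions: TBDPSCl, imidazole, CH2Cl2, 0 °C
Reagents that add atoms: tert-butyl(chloro)diphenylsilane, CC(C)(C)[Si](Cl)(c1ccccc1)c1ccccc1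
Why: Selective silylation of the primary hydroxyl (C16) in the presence of the tertiary one should leave the C13 hydroxyl free for the later etherification.

Step 11
Reactants: 17 silyl ether
Product: 19 (2R)-1-[(tert-butyldiphenylsilyl)oxy]-2-(2,2-dimethoxyethyl)-6-(trimethylsilyl)hex-5-yn-2-ol, via hydroxy aldehyde 18 (not isolated)
Conditions: O3, CH2Cl2/MeOH, −78 °C (indicator end point); Me2S; then CH(OMe)3, PPTS (cat.), MeOH, rt
Reagents that add atoms: methanol, CO; trimethyl orthoformate, COC(OC)OC
Why: Ozonolysis of the terminal alkene, which is much faster than ozonation of the silylalkyne, followed by acetalisation should mask C15 at the aldehyde oxidation level as a dimethyl acetal that survives every step up to the end.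

Step 12
Reactants: 19 silylalkyne
Product: 20 (2R)-1-[(tert-butyldiphenylsilyl)oxy]-2-(2,2-dimethoxyethyl)hex-5-yn-2-ol
Conditions: K2CO3 (cat.), MeOH, rt
Reagents that add atoms: none
Why: Base-catalysed methanolysis of the alkynyl C–Si bond should free the terminal alkyne while the silyl ether and the acetal stay.

Step 13
Reactants: 10 (E)-vinyl iodide; 20 terminal alkyne
Product: 21 (E)-enyne diester (4S,5R,13R; C10 epimers): 10 with iodine replaced by the alkynyl group of 20
Conditions: PdCl2(PPh3)2 (5 mol %), CuI (10 mol %), Et3N, THF, rt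
Reagents that add atoms: none
Why: Sonogashira coupling should join the two fragments at C7–C8 with retention of the (E) geometry and tolerates the free tertiary alcohol.

Step 14
Reactants: 21 (E)-enyne
Product: 22 (6R,7R)-epoxide of 21 (4S,5R,6R,7R,13R; C10 epimers)
Conditions: D-fructose-derived ketone catalyst of the Shi epoxidation (30 mol %), KHSO5 (as 2KHSO5·KHSO4·K2SO4), K2CO3, Bu4NHSO4, MeCN/dimethoxymethane–aq. borate buffer (pH 10.5), 0 °C
Reagents that add atoms: potassium peroxymonosulfate, [K+].[O-]S(=O)(=O)OO
Why: Shi epoxidation by the chiral dioxirane is chemoselective for the alkene of a conjugated enyne and its facial selectivity is reagent-controlled, so the (6R,7R)-epoxide should form whatever the ring A stereocentres prefer.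

Step 15
Reactants: 22 epoxide
Product: 24 tricyclic bis-lactone alkynol (4S,5R,6S,7R,13R; C10 epimers), via hydroxy lactone 23 (not isolated)
Conditions: CSA (20 mol %), CH2Cl2, 0 °C → rt; then toluene, 60 °C
Reagents that add atoms: none
Why: Acid-promoted 5-exo opening of the epoxide at C6 by the carbonyl oxygen of the tert-butyl ester (neighbouring-group lactonisation with loss of 2-methylpropene) should give the 19,6-γ-lactone with inversion at C6, and the freed C7 hydroxyl should then lactonise onto the C20 methyl ester.

Step 16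
Reactants: 24 bis-lactone alkynol
Product: 25 (E)-α-iodo enol ether (2-(1-iodoalkylidene)oxolane; C10 epimers)
Conditions: I2, NaHCO3, MeCN, 0 °C
Reagents that add atoms: iodine, II
Why: In this 5-exo-dig iodoetherification, anti addition of the C13 hydroxyl and iodine across the alkyne should close the oxolane and place the ring oxygen cis to C7.

Step 17
Reactants: 25 iodo enol ether
Product: 26 (Z)-enol ether bis-lactone (4S,5R,6S,7R,13R; C10 epimers)
Conditions: Me2Zn, Pd(PPh3)4 (5 mol %), THF, 0 °C → rt
Reagents that add atoms: dimethylzinc, C[Zn]C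
Why: Negishi coupling should replace iodine by the C17 methyl group with retention of alkene geometry, which gives the tetrasubstituted enol ether with the ring oxygen cis to C7.

Step 18
Reactants: 26 (Z)-enol ether bis-lactone
Product: 29 ring B carboxylic acid (C4, C5, C6, C9, C10, C13 as in the target; C7=C8 alkene), via silyl ketene acetal 27 (not isolated), via silyl ester 28 (not isolated)
Conditions: LiN(iPr)2, THF, −78 °C; TBSCl, HMPA, −78 °C → rt; toluene, 90 °C; aq. citric acid
Reagents that add atoms: none
Why: Ireland–Claisen rearrangement of a lactone silyl ketene acetal: C10–H of the δ-lactone is the only enolisable position (C4 is quaternary), O-silylation gives the cyclic ketene acetal 27, and a concerted suprafacial [3,3] shift forms C9–C10 while the allylic C7–O bond breaks to give silyl ester 28. The closest known reaction type is the ester-enolate Claisen ring transposition of six-membered lactones that carry an alkenyl group on the carbinol carbon, which gives cyclohexene carboxylic acids. Ring B (C5–C6–C7–C8–C9–C10) is closed through the pericyclic array C10=C20–O–C7–C8=C9, which the two-atom C5–C6 bridge between C7 and C10 forces into a boat (bicyclo[2.2.2]octane-like) geometry, and the temporary δ-lactone is opened in the same event. C10 is controlled by the (7R) carbinol centre, because C9 can reach the ketene acetal only on the lactone face that carries the alkenyl group, which puts C20 on the β face and makes the ring A/ring B fusion trans. C9 is controlled by the boat geometry together with the (Z)-enol ether (ring oxygen cis to C7), which places the ether oxygen axial (α) and C11 equatorial. The step needs site-selective enolisation and a concerted rather than ionic C7–O cleavage; the first is secured by the quaternary C4, the second by the non-polar medium, base-washed glassware and the rate gain from the oxygen donor on the allyl terminus.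

Step 19
Reactants: 29 ring B acid
Product: 31 C20 primary alcohol, via acyl fluoride 30 (not isolated)
Conditions: cyanuric fluoride, pyridine, CH2Cl2, −10 °C → rt; then NaBH4, MeOH, 0 °C
Reagents that add atoms: none
Why: Activation of the hindered neopentyl acid as the small acyl fluoride and borohydride reduction should give the C20 alcohol without touching the γ-lactone or the alkene, whereas a borane reduction would risk hydroboration.

Step 20
Reactants: 31 C20 alcohol
Product: 32 saturated alcohol (C8 as in the target)
Conditions: [Ir(cod)(PCy3)(py)]PF6 (10 mol %), H2 (10 bar), CH2Cl2, rt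
Reagents that add atoms: none
Why: In this hydroxyl-directed homogeneous hydrogenation the axial C20 hydroxymethyl group should bind iridium and deliver hydrogen to the β face of the C7=C8 alkene, which sets C8 with H β and the methyl group α (equatorial).

Step 21
Reactants: 32 saturated alcohol
Product: 33 C20 acetate
Conditions: Ac2O, pyridine, DMAP (cat.), CH2Cl2, rt
Reagents that add atoms: acetic anhydride, CC(=O)OC(C)=O
Why: Standard acylation of the only free hydroxyl should install the acetate of the target.

Step 22
Reactants: 33 acetate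
Product: 36 spiro lactol (anomers at C15), via primary alcohol 34 (not isolated), via hydroxy aldehyde 35 (not isolated)
Conditions: TBAF, AcOH, THF, rt; then AcOH/H2O (3:1), 40 °C
Reagents that add atoms: water, O
Why: Buffered fluoride desilylation should free the C16 hydroxyl without acetate migration, and mild acid hydrolysis of the dimethyl acetal gives the aldehyde, which should close to the five-membered lactol.

Step 23
Reactants: 36 spiro lactol
Product: 38 target CNP0218619.1, via anomeric mesylate 37 (not isolated)
Conditions: MsCl, Et3N, CH2Cl2, −20 °C → reflux; chromatography on Et3N-deactivated silica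
Reagents that add atoms: none
Why: Lactol dehydration by O-mesylation at the anomeric carbon and amine-induced elimination of a C14 hydrogen (C13 has none) should give the 2,3-dihydrofuran under basic conditions, which avoid the acid-induced opening of the spiro ether to a furan.

**Compound list**

1 | 3-methylfuran-2(5H)-one | CC1=CCOC1=O | starting material
2 | 5-bromo-3-methylfuran-2(5H)-one (racemic) | CC1=CC(Br)OC1=O | intermediate
3 | (−)-menthol, (1R,2S,5R)-5-methyl-2-(propan-2-yl)cyclohexan-1-ol | CC(C)[C@@H]1CC[C@@H](C)C[C@H]1O | starting material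
4 | (5R)-3-methyl-5-[(1R,2S,5R)-menthyloxy]furan-2(5H)-one | CC1=C[C@H](O[C@@H]2C[C@H](C)CC[C@H]2C(C)C)OC1=O | intermediate
5 | methyl 5-bromopentanoate | COC(=O)CCCCBr | starting material
6 | lithium lactone enolate of the Michael adduct (new chain trans to menthyloxy; not isolated) | [Li+].[O-]C1=C(C)[C@@H](C(CCCBr)C(=O)OC)[C@H](O[C@@H]2C[C@H](C)CC[C@H]2C(C)C)O1 | intermediate
7 | methyl (3R,3aR,7aS)-7a-methyl-3-[(1R,2S,5R)-menthyloxy]-1-oxooctahydroisobenzofuran-4-carboxylate (C10 epimers) | COC(=O)C1CCC[C@]2(C)C(=O)O[C@@H](O[C@@H]3C[C@H](C)CC[C@H]3C(C)C)[C@H]12 | intermediate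
8 | methyl (3aR,7aS)-3-hydroxy-7a-methyl-1-oxooctahydroisobenzofuran-4-carboxylate (lactol anomers, C10 epimers) | COC(=O)C1CCC[C@]2(C)C(=O)OC(O)[C@H]12 | intermediate
9 | 1-tert-butyl 3-methyl (1S,2R)-2-formyl-1-methylcyclohexane-1,3-dicarboxylate (C10 epimers) | COC(=O)C1CCC[C@](C)(C(=O)OC(C)(C)C)[C@@H]1C=O | intermediate
10 | 1-tert-butyl 3-methyl (1S,2S)-2-[(E)-2-iodoethenyl]-1-methylcyclohexane-1,3-dicarboxylate (C10 epimers) | COC(=O)C1CCC[C@](C)(C(=O)OC(C)(C)C)[C@@H]1/C=C/I | intermediate
11 | prop-2-yn-1-ol | OCC#C | starting material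
12 | (4-bromobut-1-yn-1-yl)trimethylsilane | C[Si](C)(C)C#CCCBr | starting material
13 | [4-(trimethylsilyl)but-3-yn-1-yl]magnesium bromide (not isolated) | C[Si](C)(C)C#CCC[Mg]Br | intermediate
14 | 2-methylidene-6-(trimethylsilyl)hex-5-yn-1-ol | C=C(CO)CCC#C[Si](C)(C)C | intermediate
15 | [(2S)-2-[4-(trimethylsilyl)but-3-yn-1-yl]oxiran-2-yl]methanol | OC[C@@]1(CCC#C[Si](C)(C)C)CO1 | intermediate
16 | (2R)-2-(prop-2-en-1-yl)-6-(trimethylsilyl)hex-5-yne-1,2-diol | OC[C@](O)(CC=C)CCC#C[Si](C)(C)C | intermediate
17 | (2R)-1-[(tert-butyldiphenylsilyl)oxy]-2-(prop-2-en-1-yl)-6-(trimethylsilyl)hex-5-yn-2-ol | CC(C)(C)[Si](c1ccccc1)(c1ccccc1)OC[C@](O)(CC=C)CCC#C[Si](C)(C)C | intermediate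
18 | (3R)-3-{[(tert-butyldiphenylsilyl)oxy]methyl}-3-hydroxy-7-(trimethylsilyl)hept-6-ynal (not isolated) | CC(C)(C)[Si](c1ccccc1)(c1ccccc1)OC[C@](O)(CC=O)CCC#C[Si](C)(C)C | intermediate
19 | (2R)-1-[(tert-butyldiphenylsilyl)oxy]-2-(2,2-dimethoxyethyl)-6-(trimethylsilyl)hex-5-yn-2-ol | CC(C)(C)[Si](c1ccccc1)(c1ccccc1)OC[C@](O)(CC(OC)OC)CCC#C[Si](C)(C)C | intermediate
20 | (2R)-1-[(tert-butyldiphenylsilyl)oxy]-2-(2,2-dimethoxyethyl)hex-5-yn-2-ol | CC(C)(C)[Si](c1ccccc1)(c1ccccc1)OC[C@](O)(CC(OC)OC)CCC#C | intermediate
21 | (E)-enyne diester: 1-tert-butyl 3-methyl 2-[(1E,7R)-7-{[(tert-butyldiphenylsilyl)oxy]methyl}-7-hydroxy-9,9-dimethoxynon-1-en-3-yn-1-yl]-1-methylcyclohexane-1,3-dicarboxylate (4S,5R; C10 epimers) | COC(=O)C1CCC[C@](C)(C(=O)OC(C)(C)C)[C@@H]1/C=C/C#CCC[C@@](O)(CC(OC)OC)CO[Si](c2ccccc2)(c2ccccc2)C(C)(C)C | intermediate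
22 | (6R,7R)-trans-epoxide of 21 (4S,5R,13R; C10 epimers) | COC(=O)C1CCC[C@](C)(C(=O)OC(C)(C)C)[C@@H]1[C@H]2O[C@@H]2C#CCC[C@@](O)(CC(OC)OC)CO[Si](c3ccccc3)(c3ccccc3)C(C)(C)C | intermediate
23 | hydroxy 19,6-γ-lactone methyl ester (4S,5R,6S,7R,13R; C7 side chain cis to ring A on the lactone; not isolated) | COC(=O)C1CCC[C@]2(C)C(=O)O[C@H]([C@H](O)C#CCC[C@@](O)(CC(OC)OC)CO[Si](c3ccccc3)(c3ccccc3)C(C)(C)C)[C@H]12 | intermediate
24 | tricyclic bis-lactone alkynol: ring A, 19,6-γ-lactone and C20–O–C7 δ-lactone (4S,5R,6S,7R,13R; C10 epimers) | O=C1O[C@H](C#CCC[C@@](O)(CC(OC)OC)CO[Si](c4ccccc4)(c4ccccc4)C(C)(C)C)[C@H]2OC(=O)[C@@]3(C)CCCC1[C@@H]23 | intermediate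
25 | bis-lactone with (E)-2-(1-iodoalkylidene)oxolane on C7 (iodine trans to ring oxygen; C10 epimers) | O=C1O[C@H](/C(I)=C4/CC[C@@](CC(OC)OC)(CO[Si](c5ccccc5)(c5ccccc5)C(C)(C)C)O4)[C@H]2OC(=O)[C@@]3(C)CCCC1[C@@H]23 | intermediate
26 | bis-lactone with (Z)-2-(1-methylalkylidene)oxolane on C7 (ring oxygen cis to C7; 4S,5R,6S,7R,13R; C10 epimers) | O=C1O[C@H](/C(C)=C4/CC[C@@](CC(OC)OC)(CO[Si](c5ccccc5)(c5ccccc5)C(C)(C)C)O4)[C@H]2OC(=O)[C@@]3(C)CCCC1[C@@H]23 | intermediate
27 | cyclic tert-butyldimethylsilyl ketene acetal of 26 (C10=C20; not isolated) | CC(C)(C)[Si](C)(C)OC1=C2CCC[C@]3(C)C(=O)O[C@@H]([C@H]23)[C@H](O1)/C(C)=C4/CC[C@@](CC(OC)OC)(CO[Si](c5ccccc5)(c5ccccc5)C(C)(C)C)O4 | intermediate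
28 | tert-butyldimethylsilyl ester of 29 (not isolated) | CC(C)(C)[Si](C)(C)OC(=O)[C@@]12CCC[C@]3(C)C(=O)O[C@H](C=C(C)[C@]14CC[C@@](CC(OC)OC)(CO[Si](c5ccccc5)(c5ccccc5)C(C)(C)C)O4)[C@H]23 | intermediate
29 | ring B acid: 9,13-epoxy-19,6-olide with C7=C8 alkene and C20 carboxylic acid (all stereocentres as in the target) | OC(=O)[C@@]12CCC[C@]3(C)C(=O)O[C@H](C=C(C)[C@]14CC[C@@](CC(OC)OC)(CO[Si](c5ccccc5)(c5ccccc5)C(C)(C)C)O4)[C@H]23 | intermediate
30 | acyl fluoride of 29 (not isolated) | FC(=O)[C@@]12CCC[C@]3(C)C(=O)O[C@H](C=C(C)[C@]14CC[C@@](CC(OC)OC)(CO[Si](c5ccccc5)(c5ccccc5)C(C)(C)C)O4)[C@H]23 | intermediate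
31 | C20 primary alcohol with C7=C8 alkene | OC[C@@]12CCC[C@]3(C)C(=O)O[C@H](C=C(C)[C@]14CC[C@@](CC(OC)OC)(CO[Si](c5ccccc5)(c5ccccc5)C(C)(C)C)O4)[C@H]23 | intermediate
32 | saturated C20 alcohol (8R, methyl α; all ring stereocentres as in the target) | OC[C@@]12CCC[C@]3(C)C(=O)O[C@H](C[C@@H](C)[C@]14CC[C@@](CC(OC)OC)(CO[Si](c5ccccc5)(c5ccccc5)C(C)(C)C)O4)[C@H]23 | intermediate
33 | C20 acetate with C16 silyl ether and C15 dimethyl acetal | CC(=O)OC[C@@]12CCC[C@]3(C)C(=O)O[C@H](C[C@@H](C)[C@]14CC[C@@](CC(OC)OC)(CO[Si](c5ccccc5)(c5ccccc5)C(C)(C)C)O4)[C@H]23 | intermediate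
34 | C16 primary alcohol with C15 dimethyl acetal (not isolated) | CC(=O)OC[C@@]12CCC[C@]3(C)C(=O)O[C@H](C[C@@H](C)[C@]14CC[C@@](CC(OC)OC)(CO)O4)[C@H]23 | intermediate
35 | C16 hydroxy C15 aldehyde (not isolated) | CC(=O)OC[C@@]12CCC[C@]3(C)C(=O)O[C@H](C[C@@H](C)[C@]14CC[C@@](CC=O)(CO)O4)[C@H]23 | intermediate
36 | spiro lactol (C15 hemiacetal, anomers) | CC(=O)OC[C@@]12CCC[C@]3(C)C(=O)O[C@H](C[C@@H](C)[C@]14CC[C@]1(CC(O)OC1)O4)[C@H]23 | intermediate
37 | anomeric mesylate of 36 (not isolated) | CC(=O)OC[C@@]12CCC[C@]3(C)C(=O)O[C@H](C[C@@H](C)[C@]14CC[C@]1(CC(OS(C)(=O)=O)OC1)O4)[C@H]23 | intermediate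
38 | CNP0218619.1 (20-acetoxy-9,13:15,16-diepoxylabd-14-en-19,6-olide; 4S,5R,6R,8R,9R,10S,13R) | CC(=O)OC[C@@]12CCC[C@]3(C)C(=O)O[C@H](C[C@@H](C)[C@]14CC[C@]1(C=COC1)O4)[C@H]23 | target

**Totals**

Total step count: 23.
Longest linear sequence: 17 steps (steps 1–6 then 13–23; the branch through steps 7–12 then 13–23 is equally long).

**Steps most likely to fail**

Step 18 (Ireland–Claisen ring closure). What may go wrong is heterolysis of the allylic C7–O bond of the very electron-rich enol ether (a vinylogous acylal), in 26 or in its ketene acetal, in competition with the concerted shift; the same lability also threatens the palladium step that makes 26. The fallback runs the shift before the methyl group is introduced, on the less electron-rich iodoalkylidene. Setting out from 25, LiN(iPr)2/TBSCl/HMPA in THF at −78 °C should give the iodo silyl ketene acetal F1, heating in toluene the iodo silyl ester F2, and aqueous citric acid the iodo acid F3. A Negishi methylation of the ring B alkenyl iodide of F3 (Me2Zn, Pd(PPh3)4, THF; oxidative addition to the C–I bond should outrun any reaction of the allylic 19,6-lactone) then comes back to the route at 29. The geometry argument is unchanged, because iodine occupies the place of the methyl group.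

Step 15 (epoxide-opening lactonisation). What may go wrong is a cation-like opening of the protonated epoxide at the propargylic carbon C7 (6-endo attack) or participation of the C20 ester, either of which would give the wrong lactone pattern. The fallback changes the nucleophile to a free carboxylate, so that the opening is a plain 5-exo SN2 displacement under basic to weakly acidic aqueous conditions. Setting out from 10, TFA in CH2Cl2 should cleave the tert-butyl ester to the vinyl iodide acid F4. Sonogashira coupling of F4 with 20 should give the enyne acid F5, and Shi epoxidation at pH 10.5 the epoxy acid F6 (as its carboxylate). On adjustment to pH 4, F6 should close at C6 with inversion and come back to the route at 23, which is lactonised to 24 with CSA in toluene as in step 15.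

Step 20 (directed hydrogenation). What may go wrong is poor facial selectivity or no turnover, because the trisubstituted alkene is flanked by the spiro carbon and the directing hydroxyl is two carbons removed from the nearer alkene carbon. The fallback replaces coordination-directed syn delivery by a stepwise radical hydrogenation through hydrogen-atom transfer: Mn(dpm)3 (cat.), PhSiH3, t-BuOOH, i-PrOH, rt. Setting out from 31, the tertiary C8 radical should take up its second hydrogen axially, which gives the thermodynamically preferred equatorial C17 methyl group, and the sequence comes back to the route at 32 without any new compound.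

**Further compounds**

F1 | step 18 | cyclic tert-butyldimethylsilyl ketene acetal of iodide 25 | CC(C)(C)[Si](C)(C)OC1=C2CCC[C@]3(C)C(=O)O[C@@H]([C@H]23)[C@H](O1)/C(I)=C4/CC[C@@](CC(OC)OC)(CO[Si](c5ccccc5)(c5ccccc5)C(C)(C)C)O4
F2 | step 18 | tert-butyldimethylsilyl ester of the ring B iodoalkene acid | CC(C)(C)[Si](C)(C)OC(=O)[C@@]12CCC[C@]3(C)C(=O)O[C@H](C=C(I)[C@]14CC[C@@](CC(OC)OC)(CO[Si](c5ccccc5)(c5ccccc5)C(C)(C)C)O4)[C@H]23
F3 | step 18 | ring B acid with C7=C8 iodoalkene (8-iodo analogue of 29) | OC(=O)[C@@]12CCC[C@]3(C)C(=O)O[C@H](C=C(I)[C@]14CC[C@@](CC(OC)OC)(CO[Si](c5ccccc5)(c5ccccc5)C(C)(C)C)O4)[C@H]23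
F4 | step 15 | (1S,2S)-2-[(E)-2-iodoethenyl]-3-(methoxycarbonyl)-1-methylcyclohexane-1-carboxylic acid (C10 epimers) | COC(=O)C1CCC[C@](C)(C(=O)O)[C@@H]1/C=C/I
F5 | step 15 | (E)-enyne C19 acid (21 with free carboxylic acid in place of the tert-butyl ester) | COC(=O)C1CCC[C@](C)(C(=O)O)[C@@H]1/C=C/C#CCC[C@@](O)(CC(OC)OC)CO[Si](c2ccccc2)(c2ccccc2)C(C)(C)C
F6 | step 15 | (6R,7R)-epoxy C19 acid | COC(=O)C1CCC[C@](C)(C(=O)O)[C@@H]1[C@H]2O[C@@H]2C#CCC[C@@](O)(CC(OC)OC)CO[Si](c3ccccc3)(c3ccccc3)C(C)(C)C
F0 | step 20 | none | none
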